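**Retrosynthetic overview**
1. Target: trans-fused daucane (bicyclo[5.3.0]decane), (1S,2R,4S,5R,6R,8S,9R). Late operations: C2 acetate by inversion, C6 anisate, C8–C9 epoxide directed by the 6α-OH, 6α-OH by 4β-OH-directed reduction of a C6 ketone.
2. Enabling feature: the seven-membered ring C1–C10–C9–C8–C7–C6–C5 is a masked cyclohepta-1,4-diene. The epoxide is alkene C8=C9, the C5–H/C6–O pair is a hydrolysed enol ether C5=C6, C7 is the lone CH2 between them, and the quaternary C1–C10 bond lies opposite.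
3. Key disconnection: C1–C10 (Cope) plus C6–C8/C7–C8 (cyclopropanation), i.e. a formal (4+3) of a Rh-vinylcarbenoid (C8–C9–C10, ester at C8 as the future C14 methyl) with a 2-silyloxydiene (C7=C6–C5=C1) on a preformed cyclopentene.
4. Ring order: cyclopentene from the chiral pool (its C2 silyloxy group controls C4, is matched with the catalyst for C1, and is inverted at the end) → seven-membered carbocycle closed last via a transient cyclopropane → epoxide as a late functional group.

Key step: step 8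

Remark (convention and assumption): daucane numbering is used for all bicyclic compounds. C1 is the quaternary ring-fusion carbon (angular methyl C15); C2, C3, C4 (isopropyl) and C5 (ring-fusion CH) complete the five-membered ring; C6, C7, C8 (bears C14), C9 and C10 complete the seven-membered ring. β is the face of the angular methyl. (4S)-4-(tert-Butyldimethylsilyloxy)cyclopent-2-en-1-one (1) is taken as commercially available.

**Step 1**
Reactants: 1 (4S)-4-(tert-butyldimethylsilyloxy)cyclopent-2-en-1-one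
Product: 2 trimethylsilyl enol ether of (3S,4S)-4-(tert-butyldimethylsilyloxy)-3-methylcyclopentan-1-one (methyl trans to OTBS)
Conditions: Me2CuLi (from MeLi, CuI), Me3SiCl, THF/Et2O, −78 °C
Reagents that add atoms: lithium dimethylcuprate [Li+].C[Cu-]C; chlorotrimethylsilane C[Si](C)(C)Cl
Why: Gilman cuprate 1,4-addition with in situ silyl trapping should place the methyl anti to the silyloxy group (this centre is erased in step 2) and capture the regiodefined enolate before β-elimination of silyloxide.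

**Step 2**
Reactants: 2 trimethylsilyl enol ether of (3S,4S)-4-(tert-butyldimethylsilyloxy)-3-methylcyclopentan-1-one
Product: 3 (4S)-4-(tert-butyldimethylsilyloxy)-3-methylcyclopent-2-en-1-one
Conditions: Pd(OAc)2 (10 mol %), O2 (1 atm), DMSO, rt
Reagents that add atoms: none
Why: Saegusa–Ito oxidation (aerobic catalytic variant) of the regiodefined enol ether should give only the C2=C3 enone and leaves the C4 stereocentre untouched.

**Step 3**
Reactants: 3 (4S)-4-(tert-butyldimethylsilyloxy)-3-methylcyclopent-2-en-1-one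
Product: 4 (4S)-4-(tert-butyldimethylsilyloxy)-2-iodo-3-methylcyclopent-2-en-1-one
Conditions: I2, pyridine, DMAP (cat.), CH2Cl2, rt
Reagents that add atoms: iodine II
Why: α-Iodination of an enone by amine conjugate addition, iodination of the enolate and elimination is standard for cyclopentenones, including β-substituted ones.

**Step 4**
Reactants: 4 (4S)-4-(tert-butyldimethylsilyloxy)-2-iodo-3-methylcyclopent-2-en-1-one
Product: 5 (1S,4S)-4-(tert-butyldimethylsilyloxy)-2-iodo-3-methyl-1-(propan-2-yl)cyclopent-2-en-1-ol (OH cis to OTBS)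
Conditions: i-PrMgCl, anhydrous CeCl3, THF, −78 °C
Reagents that add atoms: isopropylmagnesium chloride CC(C)[Mg]Cl
Why: Organocerium 1,2-addition (no enolisation, reduction or I/Mg exchange) should occur on the carbonyl face anti to the 4-silyloxy group, which sets the future C4 carbinol (OH β, isopropyl α).

**Step 5**
Reactants: 5 (1S,4S)-4-(tert-butyldimethylsilyloxy)-2-iodo-3-methyl-1-(propan-2-yl)cyclopent-2-en-1-ol
Product: 7 1-[(3S,5S)-3-(tert-butyldimethylsilyloxy)-5-hydroxy-2-methyl-5-(propan-2-yl)cyclopent-1-en-1-yl]ethan-1-one, via dilithio species 6 (not isolated)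
Conditions: t-BuLi (3.1 equiv), THF, −78 °C; then MeC(O)N(OMe)Me, −78 to 0 °C; aq NH4Cl
Reagents that add atoms: N-methoxy-N-methylacetamide CC(=O)N(C)OC
Why: Iodine–lithium exchange on the lithium alkoxide followed by Weinreb ketone synthesis should give the methyl ketone without over-addition; carrying the free alkoxide avoids silyl migration to carbon.

**Step 6**
Reactants: 7 1-[(3S,5S)-3-(tert-butyldimethylsilyloxy)-5-hydroxy-2-methyl-5-(propan-2-yl)cyclopent-1-en-1-yl]ethan-1-one
Product: 8 (3S,5S)-3-(tert-butyldimethylsilyloxy)-2-methyl-5-(propan-2-yl)-5-(triethylsilyloxy)-1-[1-(triethylsilyloxy)ethenyl]cyclopent-1-ene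
Conditions: Et3SiOTf (2.6 equiv), Et3N, CH2Cl2, −78 to 0 °C
Reagents that add atoms: triethylsilyl trifluoromethanesulfonate CC[Si](CC)(CC)OS(=O)(=O)C(F)(F)F
Why: Silyl triflate/amine soft enolisation should remove a proton from the acetyl CH3 (least hindered α′ position) to give the cross-conjugated 2-silyloxydiene, and the same reagent silylates the hindered tertiary alcohol.

**Step 7**
Reactants: 9 methyl but-3-enoate
Product: 10 methyl 2-diazobut-3-enoate
Conditions: 4-acetamidobenzenesulfonyl azide, DBU, MeCN, 0 °C; used cold and fresh as a pentane solution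
Reagents that add atoms: 4-acetamidobenzenesulfonyl azide CC(=O)Nc1ccc(cc1)S(=O)(=O)N=[N+]=[N-]
Why: Regitz diazo transfer to the dienolate of the β,γ-unsaturated ester is the standard entry to vinyldiazoacetates.

**Step 8**
Reactants: 8 (3S,5S)-3-(tert-butyldimethylsilyloxy)-2-methyl-5-(propan-2-yl)-5-(triethylsilyloxy)-1-[1-(triethylsilyloxy)ethenyl]cyclopent-1-ene; 10 methyl 2-diazobut-3-enoate
Product: 12 methyl (1S,2S,4S)-2-(tert-butyldimethylsilyloxy)-4,6-bis(triethylsilyloxy)dauca-5,8-dien-14-oate, via cis-divinylcyclopropane 11 (not isolated)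
Conditions: Rh2(R-DOSP)4 (1 mol %), slow addition of 10 (2 equiv), hexanes, −78 °C to rt, then 60 °C
Reagents that add atoms: none
Why: The Rh(II) catalyst converts 10 into a donor/acceptor vinylcarbenoid that cyclopropanates the terminal, electron-rich 2-silyloxy enol ether C6=C7 of 8 to give cis-divinylcyclopropane 11, which undergoes a boat-like [3,3] Cope shift that breaks C6–C8 and forms C1–C10; the closest known reaction type is the Rh-vinylcarbenoid tandem cyclopropanation/Cope rearrangement (formal (4+3)) with 2-oxygenated dienes and with dienes whose disubstituted terminus becomes a quaternary centre. The seven-membered ring is closed in the sigmatropic step as a 1,4-cycloheptadiene (enol ether C5=C6, enoate C8=C9), the cyclopropane being only a temporary ring. The quaternary centre C1 (S) is set by chirality transfer: the catalyst should fix the cyclopropane as (1R,2S), and in the only productive boat rotamer (C1 tucked under C7) C10 can reach only the α face of C1, which is also the face anti to the C2 silyloxy group, so catalyst and substrate are matched. The step needs carbenoid rather than vinylogous reactivity (secured by the hydrocarbon solvent and the electron-rich prolinate catalyst), attack at C6=C7 rather than the tetrasubstituted C1=C5 (sterics and the oxygen donor), and the cyclopentenyl group cis to the vinyl group (the usual placement of the alkene substituent; a trans isomer can still epimerise on warming through the silyloxy/ester-activated C6–C8 bond).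

**Step 9**
Reactants: 12 methyl (1S,2S,4S)-2-(tert-butyldimethylsilyloxy)-4,6-bis(triethylsilyloxy)dauca-5,8-dien-14-oate
Product: 13 (1S,2S,4S)-2-(tert-butyldimethylsilyloxy)-4,6-bis(triethylsilyloxy)dauca-5,8-dien-14-ol
Conditions: DIBAL-H (2.5 equiv), CH2Cl2, −78 °C; Rochelle salt
Reagents that add atoms: none
Why: DIBAL 1,2-reduction of the conjugated ester should give the primary allylic alcohol; silyl ethers and the silyl enol ether are inert.

**Step 10**
Reactants: 13 (1S,2S,4S)-2-(tert-butyldimethylsilyloxy)-4,6-bis(triethylsilyloxy)dauca-5,8-dien-14-ol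
Product: 15 (1S,2S,4S)-2-(tert-butyldimethylsilyloxy)-4,6-bis(triethylsilyloxy)dauca-5,8-diene, via allylic mesylate 14 (not isolated)
Conditions: Ms2O, Et3N, CH2Cl2, −20 °C; then LiEt3BH, THF, 0 °C
Reagents that add atoms: none
Why: Sulfonate activation and SN2 hydride displacement at the primary allylic carbon should give the C14 methyl group without allylic transposition of C8=C9.

**Step 11**
Reactants: 15 (1S,2S,4S)-2-(tert-butyldimethylsilyloxy)-4,6-bis(triethylsilyloxy)dauca-5,8-diene
Product: 16 (1S,2S,4S,5S)-2-(tert-butyldimethylsilyloxy)-4-hydroxydauc-8-en-6-one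
Conditions: HF·pyridine, pyridine, THF, 0 °C to rt
Reagents that add atoms: none
Why: Buffered fluoride desilylation should cleave the enol silyl ether (ketonisation at C5) and the tertiary TES ether but not the hindered secondary TBS ether; the trans-fused ketone (H-5 α, C6 anti to the C4 isopropyl) is expected to be favoured and C5 stays epimerisable until step 12.

**Step 12**
Reactants: 16 (1S,2S,4S,5S)-2-(tert-butyldimethylsilyloxy)-4-hydroxydauc-8-en-6-one
Product: 17 (1S,2S,4S,5R,6R)-2-(tert-butyldimethylsilyloxy)dauc-8-ene-4,6-diol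
Conditions: Me4NBH(OAc)3, MeCN/AcOH, −20 °C
Reagents that add atoms: none
Why: Evans–Saksena reduction: the 4β-alkoxyborohydride should deliver hydride intramolecularly to the β face of the C6 ketone, giving the 6α-alcohol (1,3-anti diol).

**Step 13**
Reactants: 17 (1S,2S,4S,5R,6R)-2-(tert-butyldimethylsilyloxy)dauc-8-ene-4,6-diol
Product: 18 (1S,2S,4S,5R,6R,8S,9R)-2-(tert-butyldimethylsilyloxy)-8,9-epoxydaucane-4,6-diol
Conditions: VO(acac)2 (5 mol %), t-BuOOH, CH2Cl2, 0 °C to rt
Reagents that add atoms: tert-butyl hydroperoxide CC(C)(C)OO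
Why: Vanadium-catalysed hydroxyl-directed epoxidation: the homoallylic 6α-OH should deliver oxygen to the α face of C8=C9.

**Step 14**
Reactants: 18 (1S,2S,4S,5R,6R,8S,9R)-2-(tert-butyldimethylsilyloxy)-8,9-epoxydaucane-4,6-diol
Product: 19 (1S,2S,4S,5R,6R,8S,9R)-2-(tert-butyldimethylsilyloxy)-8,9-epoxy-4-hydroxydaucan-6-yl 4-methoxybenzoate
Conditions: 4-MeOC6H4COCl, DMAP, Et3N, CH2Cl2, 0 °C to rt
Reagents that add atoms: 4-methoxybenzoyl chloride COc1ccc(cc1)C(Cl)=O
Why: DMAP-catalysed acylation should esterify only the secondary 6-OH; the tertiary 4-OH and the epoxide are inert under these basic conditions.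

**Step 15**
Reactants: 19 (1S,2S,4S,5R,6R,8S,9R)-2-(tert-butyldimethylsilyloxy)-8,9-epoxy-4-hydroxydaucan-6-yl 4-methoxybenzoate
Product: 20 (1S,2S,4S,5R,6R,8S,9R)-8,9-epoxy-2,4-dihydroxydaucan-6-yl 4-methoxybenzoate
Conditions: Bu4NF, AcOH (1:1), THF, rt to 40 °C
Reagents that add atoms: none
Why: Acetic acid-buffered fluoride desilylation should free the 2β-alcohol without base-induced ester migration or epoxide opening.

**Step 16**
Reactants: 20 (1S,2S,4S,5R,6R,8S,9R)-8,9-epoxy-2,4-dihydroxydaucan-6-yl 4-methoxybenzoate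
Product: 21 (1S,2R,4S,5R,6R,8S,9R)-2-acetoxy-8,9-epoxy-4-hydroxydaucan-6-yl 4-methoxybenzoate (CNP0317703.1)
Conditions: PPh3, DIAD, AcOH, toluene, 0 to 40 °C
Reagents that add atoms: acetic acid CC(O)=O
Why: Mitsunobu esterification should invert the secondary C2 carbinol (S to R) and install the acetate in one operation, as in the 17β to 17α inversion of steroidal D-ring alcohols; the tertiary 4-OH does not react.

**Compound list**
1 | (4S)-4-(tert-butyldimethylsilyloxy)cyclopent-2-en-1-one | O=C1C=C[C@@H](O[Si](C)(C)C(C)(C)C)C1 | starting material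
2 | trimethylsilyl enol ether of (3S,4S)-4-(tert-butyldimethylsilyloxy)-3-methylcyclopentan-1-one | C[Si](C)(C)OC1=C[C@H](C)[C@@H](O[Si](C)(C)C(C)(C)C)C1 | intermediate
3 | (4S)-4-(tert-butyldimethylsilyloxy)-3-methylcyclopent-2-en-1-one | O=C1C=C(C)[C@@H](O[Si](C)(C)C(C)(C)C)C1 | intermediate
4 | (4S)-4-(tert-butyldimethylsilyloxy)-2-iodo-3-methylcyclopent-2-en-1-one | O=C1C(I)=C(C)[C@@H](O[Si](C)(C)C(C)(C)C)C1 | intermediate
5 | (1S,4S)-4-(tert-butyldimethylsilyloxy)-2-iodo-3-methyl-1-(propan-2-yl)cyclopent-2-en-1-ol | CC(C)[C@@]1(O)C[C@H](O[Si](C)(C)C(C)(C)C)C(C)=C1I | intermediate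
6 | dilithio species (lithium alkoxide and alkenyllithium from 5) | CC(C)[C@@]1(O[Li])C[C@H](O[Si](C)(C)C(C)(C)C)C(C)=C1[Li] | intermediate
7 | 1-[(3S,5S)-3-(tert-butyldimethylsilyloxy)-5-hydroxy-2-methyl-5-(propan-2-yl)cyclopent-1-en-1-yl]ethan-1-one | CC(C)[C@@]1(O)C[C@H](O[Si](C)(C)C(C)(C)C)C(C)=C1C(C)=O | intermediate
8 | (3S,5S)-3-(tert-butyldimethylsilyloxy)-2-methyl-5-(propan-2-yl)-5-(triethylsilyloxy)-1-[1-(triethylsilyloxy)ethenyl]cyclopent-1-ene | CC(C)[C@@]1(O[Si](CC)(CC)CC)C[C@H](O[Si](C)(C)C(C)(C)C)C(C)=C1C(=C)O[Si](CC)(CC)CC | intermediate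
9 | methyl but-3-enoate | COC(=O)CC=C | starting material
10 | methyl 2-diazobut-3-enoate | COC(=O)C(=[N+]=[N-])C=C | intermediate
11 | methyl (1R,2S)-1-ethenyl-2-[(3S,5S)-3-(tert-butyldimethylsilyloxy)-2-methyl-5-(propan-2-yl)-5-(triethylsilyloxy)cyclopent-1-en-1-yl]-2-(triethylsilyloxy)cyclopropane-1-carboxylate | COC(=O)[C@@]1(C=C)C[C@]1(O[Si](CC)(CC)CC)C2=C(C)[C@@H](O[Si](C)(C)C(C)(C)C)C[C@]2(O[Si](CC)(CC)CC)C(C)C | intermediate
12 | methyl (1S,2S,4S)-2-(tert-butyldimethylsilyloxy)-4,6-bis(triethylsilyloxy)dauca-5,8-dien-14-oate | COC(=O)C1=CC[C@]2(C)[C@@H](O[Si](C)(C)C(C)(C)C)C[C@](O[Si](CC)(CC)CC)(C(C)C)C2=C(O[Si](CC)(CC)CC)C1 | intermediate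
13 | (1S,2S,4S)-2-(tert-butyldimethylsilyloxy)-4,6-bis(triethylsilyloxy)dauca-5,8-dien-14-ol | OCC1=CC[C@]2(C)[C@@H](O[Si](C)(C)C(C)(C)C)C[C@](O[Si](CC)(CC)CC)(C(C)C)C2=C(O[Si](CC)(CC)CC)C1 | intermediate
14 | methanesulfonate of 13 | CS(=O)(=O)OCC1=CC[C@]2(C)[C@@H](O[Si](C)(C)C(C)(C)C)C[C@](O[Si](CC)(CC)CC)(C(C)C)C2=C(O[Si](CC)(CC)CC)C1 | intermediate
15 | (1S,2S,4S)-2-(tert-butyldimethylsilyloxy)-4,6-bis(triethylsilyloxy)dauca-5,8-diene | CC1=CC[C@]2(C)[C@@H](O[Si](C)(C)C(C)(C)C)C[C@](O[Si](CC)(CC)CC)(C(C)C)C2=C(O[Si](CC)(CC)CC)C1 | intermediate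
16 | (1S,2S,4S,5S)-2-(tert-butyldimethylsilyloxy)-4-hydroxydauc-8-en-6-one | CC1=CC[C@]2(C)[C@@H](O[Si](C)(C)C(C)(C)C)C[C@](O)(C(C)C)[C@H]2C(=O)C1 | intermediate
17 | (1S,2S,4S,5R,6R)-2-(tert-butyldimethylsilyloxy)dauc-8-ene-4,6-diol | CC1=CC[C@]2(C)[C@@H](O[Si](C)(C)C(C)(C)C)C[C@](O)(C(C)C)[C@H]2[C@H](O)C1 | intermediate
18 | (1S,2S,4S,5R,6R,8S,9R)-2-(tert-butyldimethylsilyloxy)-8,9-epoxydaucane-4,6-diol | O[C@@H]1C[C@]2(C)O[C@@H]2C[C@]2(C)[C@@H](O[Si](C)(C)C(C)(C)C)C[C@](O)(C(C)C)[C@@H]12 | intermediate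
19 | (1S,2S,4S,5R,6R,8S,9R)-2-(tert-butyldimethylsilyloxy)-8,9-epoxy-4-hydroxydaucan-6-yl 4-methoxybenzoate | COc1ccc(C(=O)O[C@@H]2C[C@]3(C)O[C@@H]3C[C@]3(C)[C@@H](O[Si](C)(C)C(C)(C)C)C[C@](O)(C(C)C)[C@@H]23)cc1 | intermediate
20 | (1S,2S,4S,5R,6R,8S,9R)-8,9-epoxy-2,4-dihydroxydaucan-6-yl 4-methoxybenzoate | COc1ccc(C(=O)O[C@@H]2C[C@]3(C)O[C@@H]3C[C@]3(C)[C@@H](O)C[C@](O)(C(C)C)[C@@H]23)cc1 | intermediate
21 | (1S,2R,4S,5R,6R,8S,9R)-2-acetoxy-8,9-epoxy-4-hydroxydaucan-6-yl 4-methoxybenzoate | COc1ccc(C(=O)O[C@@H]2C[C@]3(C)O[C@@H]3C[C@]3(C)[C@H](OC(C)=O)C[C@](O)(C(C)C)[C@@H]23)cc1 | target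

**Step count and risks**
Total step count: 16. Longest linear sequence: 15 steps (1 to 21 through steps 1–6 and 8–16); step 7 is the one-step side branch to 10.

Steps most likely to fail:

1. Step 8. What may go wrong: carbenoid dimerisation or vinylogous reaction instead of cyclopropanation, formation of the wrong or the trans cyclopropane diastereomer, and a slow Cope shift at the tetrasubstituted C1 terminus. Fallback without a diazo compound, from 5 back to 15: the dilithio species 6 (from 5 as in step 5) would be acylated with (E)-N-methoxy-N,2-dimethylbut-2-enamide to give (E)-1-[(3S,5S)-3-(tert-butyldimethylsilyloxy)-5-hydroxy-2-methyl-5-(propan-2-yl)cyclopent-1-en-1-yl]-2-methylbut-2-en-1-one F1. KHMDS/Et3SiCl (γ-deprotonation of the tigloyl methyl, O-silylation of both oxygens) should give the bis-silylated 2-silyloxy triene F2 with the cyclopentenyl and vinyl groups cis across C6=C8. Simmons–Smith cyclopropanation (Et2Zn, CH2I2) of the electron-rich enol ether double bond would give the (1R,2S)-1-silyloxy-2-methyl-2-vinyl cis-divinylcyclopropane F3, and heating (toluene, 80–110 °C) should give 15 directly by the same Cope shift, so steps 9 and 10 fall away. Facial selectivity would then be substrate-controlled and diastereomers would be separated at F3 or 15.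

2. Step 11. What may go wrong: ketonisation on the wrong face of C5 (cis ring fusion) and loss of the tertiary C4 hydroxyl by dehydration to the C4=C5 enone. Fallback, from 15 back to 16, by unmasking in two stages: K2CO3/MeOH at 0 °C would cleave only the enol silyl ether to give (1S,2S,4S,5S)-2-(tert-butyldimethylsilyloxy)-4-(triethylsilyloxy)dauc-8-en-6-one F4. Its C5 centre can be equilibrated to the trans-fused isomer with DBU without retro-aldol cleavage, because O4 is still silylated. HF·pyridine would then remove the tertiary TES group to give 16.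

3. Step 16. What may go wrong: no SN2 displacement at the neopentyl-type C2 carbinol, elimination to the C2=C3 alkene, or retention through an acyloxyphosphonium pathway. Fallback, from 20 back to 21, by redox inversion: Dess–Martin oxidation would give the 2-ketone (1S,4S,5R,6R,8S,9R)-8,9-epoxy-4-hydroxy-2-oxodaucan-6-yl 4-methoxybenzoate F5, a β-hydroxy ketone with respect to the 4β-OH. Me4NBH(OAc)3 (Evans–Saksena) should deliver hydride from the β face to give the 2α-alcohol (1S,2R,4S,5R,6R,8S,9R)-8,9-epoxy-2,4-dihydroxydaucan-6-yl 4-methoxybenzoate F6 (2,4-anti diol). Ac2O/DMAP would acetylate the secondary 2-OH to give 21.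

**Further compounds**
F1 | step 8 | (E)-1-[(3S,5S)-3-(tert-butyldimethylsilyloxy)-5-hydroxy-2-methyl-5-(propan-2-yl)cyclopent-1-en-1-yl]-2-methylbut-2-en-1-one | CC(C)[C@@]1(O)C[C@H](O[Si](C)(C)C(C)(C)C)C(C)=C1C(=O)/C(C)=C/C
F2 | step 8 | (3S,5S)-3-(tert-butyldimethylsilyloxy)-2-methyl-5-(propan-2-yl)-5-(triethylsilyloxy)-1-[(1E)-2-methyl-1-(triethylsilyloxy)buta-1,3-dien-1-yl]cyclopent-1-ene | CC(C)[C@@]1(O[Si](CC)(CC)CC)C[C@H](O[Si](C)(C)C(C)(C)C)C(C)=C1/C(O[Si](CC)(CC)CC)=C(/C)C=C
F3 | step 8 | (1R,2S)-1-[(3S,5S)-3-(tert-butyldimethylsilyloxy)-2-methyl-5-(propan-2-yl)-5-(triethylsilyloxy)cyclopent-1-en-1-yl]-2-ethenyl-2-methyl-1-(triethylsilyloxy)cyclopropane | C[C@@]1(C=C)C[C@]1(O[Si](CC)(CC)CC)C2=C(C)[C@@H](O[Si](C)(C)C(C)(C)C)C[C@]2(O[Si](CC)(CC)CC)C(C)C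
F4 | step 11 | (1S,2S,4S,5S)-2-(tert-butyldimethylsilyloxy)-4-(triethylsilyloxy)dauc-8-en-6-one | CC1=CC[C@]2(C)[C@@H](O[Si](C)(C)C(C)(C)C)C[C@](O[Si](CC)(CC)CC)(C(C)C)[C@H]2C(=O)C1
F5 | step 16 | (1S,4S,5R,6R,8S,9R)-8,9-epoxy-4-hydroxy-2-oxodaucan-6-yl 4-methoxybenzoate | COc1ccc(C(=O)O[C@@H]2C[C@]3(C)O[C@@H]3C[C@]3(C)C(=O)C[C@](O)(C(C)C)[C@@H]23)cc1
F6 | step 16 | (1S,2R,4S,5R,6R,8S,9R)-8,9-epoxy-2,4-dihydroxydaucan-6-yl 4-methoxybenzoate | COc1ccc(C(=O)O[C@@H]2C[C@]3(C)O[C@@H]3C[C@]3(C)[C@H](O)C[C@](O)(C(C)C)[C@@H]23)cc1
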